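Start with the lag.

| setting | zeta | alpha | theta |
|---|---|---|---|
| L | 0.0500 M | 0.0500 M | 0.0250 M |
| G | 0.125 M | 0.250 M | 0.0410 M |
| J | 0.00250 M | 0.00250 M | 0.00250 M |
| time |  |  | 4.4 h |

| run | time / h | [Q] / M |
|---|---|---|
| zeta run | 0.16 | 0 |
| zeta run | 0.48 | 0.0018 |
| zeta run | 0.92 | 0.0063 |
| zeta run | 1.5 | 0.0122 |
| zeta run | 2.1 | 0.0186 |
| zeta run | 2.8 | 0.0247 |
| zeta run | 3.6 | 0.0323 |
| zeta run | 4.4 | 0.0385 |
| alpha run | 0.16 | 0.0013 |
| alpha run | 0.48 | 0.0061 |
| alpha run | 0.92 | 0.0162 |
| alpha run | 1.5 | 0.0289 |
| alpha run | 2.1 | 0.0397 |
| alpha run | 2.8 | 0.0484 |
| alpha run | 3.6 | 0.0496 |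
| alpha run | 4.4 | 0.0498 |

(standard deviation of a reading: 3 × 10⁻⁴ M)

* the power of [G] that the first rate follows, about the charge of the zeta run; measure it at two percent of L made into Q
* Q in the theta run at 4.4 h, as a share of the L charged
* which of these the readings show (the catalyst wakes slowly / the by-product ties up the catalyst / the by-product binds the second partner / the second partner pairs with itself / nothing beyond the main steps / the product binds the second partner)

- Overall: L + G -> Q, with J as catalyst.
- Constant volume, constant temperature.
- Bound and free are read together.
- "The second partner" is G.
- An order is taken over about fifteen percent of the charge, up and down.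

Take the middle of each run first. Q climbs as though the catalyst sat full of L and waited for G, a pseudo-first-order loss of G. To test that, take the logarithm of charged [G] over present [G], with present [G] as charged [G] less Q, at two middle readings of each run, and join them by a line against time. Its slope reads 0.0903 /h in the zeta run and 0.0898 /h in the alpha run, so the running rate per [G] reads alike at these two charges.

Now run that line back to the first instants. Read off this way, it reaches zero late, at 0.363 h in the zeta run and 0.174 h in the alpha run. The alpha lag is about half the zeta lag, with twice the G. So multiply the two. The mean reads 160 M·s, and I call it the wake dose, the induction period multiplied by the [G] charged. Divide it by a charge of G and you have an estimate of that flask's lag.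

This also gives you the order. While the catalyst wakes, its active part grows with [G]t, the rate goes as [G] times that, and Q goes as the square of [G]t. At a fixed small Q, then, [G]t is fixed and the rate follows the first power of [G].

The end of the alpha run is abrupt. At 4.4 h its Q reads 0.0498 M, against 0.0500 M of L charged and 0.250 M of G, so L, charged at less than G, is the limiting reagent there.

For the theta run, the wake dose gives a lag of 1.08 h. Take the slope as 0.0901 /h and the remaining time as 3.32 h. I then reckon Q at 0.0106 M, which is 42.3 % of the L charged.

The forecast gives an order of 0.97, a theta share of 38 %, lower than my 42.3 %, and the answer the catalyst wakes slowly. Its grounds: “so the catalyst wakes slowly, apparently helped by G”, with a wake-up time of about 1.3 h for the theta run.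

The flask gives 38.2 % for the theta run, below my 42.3 %, with an order of 1.0 and the answer the catalyst wakes slowly.

Wy + L ⇌ JL, settled at all times (301.0 /M); JL + G → Q + Wy + X (43.56 /M/h); J + G → Wy + G (15.70 /M/h) The fit with nothing beyond the main steps puts the theta run at 48.4 %. The wake dose over the theta charge of G gives a lag of 1.08 h, a quarter of the 4.4 h. Taking that share off the fit's figure leaves 36.5 %.

The numbers in the tables were computed for an exercise.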